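A molecule of starting material has an easy first step: it meets dissolved coupling partner and takes one of two forks.

    starting material + coupling partner → first product (k1 = 6.1 /M/h, Ea1 = 65.0 kJ/mol)
    starting material + coupling partner → other mono adduct (k2 = 1.1 /M/h, Ea2 = 60.0 kJ/mol)
    coupling partner + first product → double product (k3 = 6.9 /M/h, Ea3 = 66.0 kJ/mol)
    coupling partner + other mono adduct → double product (k4 = 3.7 /M/h, Ea4 = 65.0 kJ/mol)
    starting material + first product → side product (k5 = 0.30 /M/h, Ea5 = 67.0 kJ/mol)
    gas ⇌ coupling partner, rate k6*(csat - [coupling partner]) (k6 = 0.28 /h, csat = 8.7 mM)
    (constants at 0 °C)

| flask | starting material | gas | temperature | time |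
|---|---|---|---|---|
| winter | 0.10 M | 8.7 mM (held) | 0 °C | 5.0 d |
| summer | 0.10 M | 8.7 mM (held) | −15 °C | 5.0 d |
| noon | 0.10 M | 8.7 mM (held) | −30 °C | 5.0 d |
- percent here means starting material units held: one side product counts as two
- at the start none of coupling partner is dissolved
- at 0 °C the constants are as listed, elsewhere as the activation energies make them
- the flask that comes out highest in amount of first product, in percent of the starting material charged, or "all alike" when all lie within 1.5 percentage points (winter / summer / noon / all alike)
- first product at the end, in percent of the starting material charged, winter
- first product at the end, in percent of the starting material charged, summer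
- first product at the end, in percent of the starting material charged, noon

One molecule can be followed by hand. Under a steady partner level c the starting material decays pseudo-first-order with k, the summed constant of the two forks. The exposure n = k·c·t counts the e-foldings a flask offers. The first fork takes a share φ of the molecules. At 0 °C the constant from first product to double product, 6.9 /M/h, lies close to k = 7.20 /M/h, so first product ends near φ·n·e^(−n), with a peak at n equal to one.

A relative error in n therefore moves the yield by (one minus n) times that error. The constants of the forks and csat count fully where n is small, hardly near one, and heavily where n is large. The transfer lag, 3.57 h, is short beside 5.0 d, but transfer must be held against demand: c starts at zero and, while the starting material stands near its charge, climbs only to the sagged level csat·k6/(k6 + k·cA), and in winter demand exceeds transfer. The side step is a further exit from first product, which this reckoning leaves out; in winter, with starting material at its charge and c at the sagged level, it runs at 1.78 times the double-product exit.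

At noon k = 0.221 /M/h, which gives n = 0.214, the sagged exposure, and 14.0%. Summer has k = 1.39 /M/h, n = 0.971, and 30.5%. Winter lies between n = 2.10 and the unsagged 7.52, so between 21.7% and 0.346%. Summer comes out highest.

The forecast also named summer, with 5%, 25% and 13.3%, saying of that flask: “First product sits near its maximum”.

The simulation gives summer highest, with 4.94% in winter, 26.0% in summer and 13.3% at noon, so the summer reckoning stood 4.5 percentage points high. The noon flask converted 19.3% of its starting material, and its exposure gives 1 − e^(−n) = 19.2%.

A repeat of noon at −45 °C has k = 0.0276 /M/h, so n = 0.0285 and the reckoning gives 2.17%. That flask gives 2.10%.

Its constants are made up; the run is a simulation.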